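**Retrosynthetic overview**
- Target ⇒ bicyclic 3,3-dichloro trione (zinc removes a temporary C3 block) ⇒ cut C1–C8: the acyl-bearing carbon C1 attacks a tertiary C8 carbocation on the C5 side chain, the ring closure of the presumed biosynthesis.
- Cation precursor (tertiary alcohol on a dearomatized, C5-quaternary acylphloroglucinol) ⇒ cut C5–prenyl: enantioselective dearomative C-prenylation of the arene.
- Side chain ⇒ cut C8–homoprenyl (Grignard on a methyl ketone) and C5–C6 (enantioselective conjugate addition of the arene to a sulcatone-derived α-methylene ketone, which sets C7).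
- Arene ⇒ phloroglucinol + isobutyryl chloride, with one chlorine on the free position to block C3.
- Ring order: the phloroglucinol six-membered ring is present from the start and is dearomatized at C5 in step 6; the second ring (C5–C6–C7–C8–C1–C9) is closed last, in step 7.

Assumption: the SMILES is read literally, i.e. (1S,5S,7S,8R) with C1 = acyl bridgehead and C5 = prenyl bridgehead, the C7 prenyl and C8 methyl cis and the C8 homoprenyl trans to the C2–C4 enol bridge (the 7-endo series, bridgeheads opposite to hyperforin); this numbering is used for all intermediates.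

**Step 1**
Reactants: 1 phloroglucinol (benzene-1,3,5-triol); 2 isobutyryl chloride (2-methylpropanoyl chloride)
Product: 3 phlorisobutyrophenone (2-methyl-1-(2,4,6-trihydroxyphenyl)propan-1-one)
Conditions: AlCl3 (3 equiv), PhNO2/CH2Cl2, 0 to 40 °C; aq. HCl work-up
Reagents that add atoms: isobutyryl chloride, CC(C)C(Cl)=O
Why: Friedel–Crafts C-acylation of the highly activated ring stops at the mono-ketone because the first acyl group deactivates the arene, and no stereocentre is formed.

**Step 2**
Reactants: 3 phlorisobutyrophenone; 4 N-chlorosuccinimide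
Product: 5 1-(3-chloro-2,4,6-trihydroxyphenyl)-2-methylpropan-1-one
Conditions: NCS (1.0 equiv, slow addition), THF, −20 to 0 °C
Reagents that add atoms: N-chlorosuccinimide, O=C1CCC(=O)N1Cl
Why: Electrophilic aromatic chlorination of one of the two equivalent free ring positions gives the mono-chloride, whose chlorine blocks C3 so that later C–C bond formation can only occur at C5, and no stereocentre is formed.

**Step 3**
Reactants: 6 6-methylhept-5-en-2-one (sulcatone); 7 paraformaldehyde
Product: 8 6-methyl-3-methylidenehept-5-en-2-one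
Conditions: (CH2O)n (2 equiv), N-methylanilinium trifluoroacetate (1 equiv), THF, reflux
Reagents that add atoms: formaldehyde (from paraformaldehyde), C=O
Why: Mannich-type α-methylenation (ammonium-salt-mediated condensation with formaldehyde) proceeds through the more substituted enol of the methyl ketone and gives the 3-methylene ketone without creating a stereocentre.

**Step 4**
Reactants: 5 1-(3-chloro-2,4,6-trihydroxyphenyl)-2-methylpropan-1-one; 8 6-methyl-3-methylidenehept-5-en-2-one
Product: 9 (3S)-3-{[3-chloro-2,4,6-trihydroxy-5-(2-methylpropanoyl)phenyl]methyl}-6-methylhept-5-en-2-one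
Conditions: 8 (1.5 equiv), (S)-N1,N1-diethyl-3,3-dimethylbutane-1,2-diamine·TfOH (20 mol%), CHCl3, 0 °C
Reagents that add atoms: 6-methyl-3-methylidenehept-5-en-2-one, CC(=O)C(=C)CC=C(C)C
Why: Aminocatalytic Friedel–Crafts conjugate addition in which the primary amine turns 8 into an iminium ion, the only free ring carbon of 5 adds to the CH2 terminus, and the chiral ammonium group protonates the resulting enamine on one face, which sets C7 as S (the catalyst antipode is used if the observed sense is the opposite).

**Step 5**
Reactants: 9 the (3S)-aryl ketone; 10 5-bromo-2-methylpent-2-ene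
Product: 11 1-{3-chloro-2,4,6-trihydroxy-5-[(2S)-3-hydroxy-3,7-dimethyl-2-(3-methylbut-2-en-1-yl)oct-6-en-1-yl]phenyl}-2-methylpropan-1-one (both C3′ epimers)
Conditions: 10, Mg, THF (Grignard reagent, 4.5 equiv); anhydrous CeCl3 (4.5 equiv), THF, −78 to 0 °C; aq. NH4Cl
Reagents that add atoms: 4-methylpent-3-enylmagnesium bromide, CC(C)=CCC[Mg]Br
Why: Organocerium-modified Grignard 1,2-addition goes to the methyl ketone, which is far more electrophilic than the hindered, phenoxide-deactivated aryl ketone, while CeCl3 suppresses enolisation so that C7 is not epimerised; the new carbinol carbon C8 forms as both epimers, which is immaterial because C8 is ionised in step 7.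

**Step 6**
Reactants: 11 the aryl tertiary alcohol; 12 prenyl bromide (1-bromo-3-methylbut-2-ene)
Product: 13 (6S)-4-chloro-3,5-dihydroxy-6-[(2S)-3-hydroxy-3,7-dimethyl-2-(3-methylbut-2-en-1-yl)oct-6-en-1-yl]-6-(3-methylbut-2-en-1-yl)-2-(2-methylpropanoyl)cyclohexa-2,4-dien-1-one (both C3′ epimers)
Conditions: 12 (1.1 equiv), O-allyl-N-(9-anthracenylmethyl)cinchoninium or -cinchonidinium bromide (10 mol%, pseudoenantiomer chosen for the C5 configuration of 13), CsOH·H2O (3 equiv), toluene/CHCl3 7:3, −40 °C
Reagents that add atoms: prenyl bromide, CC(C)=CCBr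
Why: Asymmetric phase-transfer-catalysed alkylative dearomatization in which the phloroglucinolate, ion-paired with the chiral ammonium cation, is C-alkylated by an SN2 reaction at its most electron-rich carbon C5 (C1 carries the acyl group and C3 the chlorine), the catalyst shielding one face of the ring so that the quaternary C5 centre is set under catalyst control with little influence from the remote C7 centre (the sense of induction is to be established on the first run).

**Step 7**
Reactants: 13 the dearomatized tertiary alcohol; 4 N-chlorosuccinimide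
Product: 16 (1S,5S,7S,8R)-4-hydroxy-8-methyl-5,7-bis(3-methylbut-2-en-1-yl)-8-(4-methylpent-3-en-1-yl)-1-(2-methylpropanoyl)bicyclo[3.3.1]non-3-ene-2,9-dione (target), via monocyclic gem-dichloride 14 (not isolated), via bicyclic gem-dichloride 15 (not isolated)
Conditions: NCS (1.05 equiv), CH2Cl2, 0 °C; then HCO2H (1:1 with CH2Cl2), 0 °C to rt; then Zn dust (10 equiv), rt
Reagents that add atoms: none
Why: Proposed new method: NCS first turns the C3 chloro-enol into a CCl2 group so that neither C3 nor O4 can act as a nucleophile, formic acid then ionises the tertiary alcohol much faster than it protonates the trisubstituted alkenes, O-alkylation to the cyclic enol ether is reversible in this ionising medium, and the only carbon nucleophile within reach of the C8 cation, the triketone enol carbon C1, closes the six-membered ring irreversibly through a boat-like transition state with the C7 prenyl group pseudo-equatorial and the larger homoprenyl chain on the outer face (methyl toward the C2–C4 bridge), which sets C1 (forced by the C5 bridgehead) and C8, after which zinc in the same acid removes both chlorines; the closest known reactions are the formic-acid-mediated cationic cyclization of dearomatized acylphloroglucinols to bicyclic nonane cores and the zinc/acid dehalogenation of α-halo ketones.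

**Compound list**
1 | phloroglucinol (benzene-1,3,5-triol) | Oc1cc(O)cc(O)c1 | starting material
2 | isobutyryl chloride | CC(C)C(Cl)=O | starting material
3 | phlorisobutyrophenone, 2-methyl-1-(2,4,6-trihydroxyphenyl)propan-1-one | CC(C)C(=O)c1c(O)cc(O)cc1O | intermediate
4 | N-chlorosuccinimide | O=C1CCC(=O)N1Cl | starting material
5 | 1-(3-chloro-2,4,6-trihydroxyphenyl)-2-methylpropan-1-one | CC(C)C(=O)c1c(O)cc(O)c(Cl)c1O | intermediate
6 | 6-methylhept-5-en-2-one (sulcatone) | CC(=O)CCC=C(C)C | starting material
7 | paraformaldehyde (formaldehyde unit) | C=O | starting material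
8 | 6-methyl-3-methylidenehept-5-en-2-one | CC(=O)C(=C)CC=C(C)C | intermediate
9 | (3S)-3-{[3-chloro-2,4,6-trihydroxy-5-(2-methylpropanoyl)phenyl]methyl}-6-methylhept-5-en-2-one (open form of its cyclic hemiketal) | CC(=O)[C@@H](CC=C(C)C)Cc1c(O)c(Cl)c(O)c(C(=O)C(C)C)c1O | intermediate
10 | 5-bromo-2-methylpent-2-ene | CC(C)=CCCBr | starting material
11 | 1-{3-chloro-2,4,6-trihydroxy-5-[(2S)-3-hydroxy-3,7-dimethyl-2-(3-methylbut-2-en-1-yl)oct-6-en-1-yl]phenyl}-2-methylpropan-1-one, both C3′ (= C8) epimers, C2′ (= C7) S | CC(C)=CCCC(C)(O)[C@@H](CC=C(C)C)Cc1c(O)c(Cl)c(O)c(C(=O)C(C)C)c1O | intermediate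
12 | prenyl bromide (1-bromo-3-methylbut-2-ene) | CC(C)=CCBr | starting material
13 | (6S)-4-chloro-3,5-dihydroxy-6-[(2S)-3-hydroxy-3,7-dimethyl-2-(3-methylbut-2-en-1-yl)oct-6-en-1-yl]-6-(3-methylbut-2-en-1-yl)-2-(2-methylpropanoyl)cyclohexa-2,4-dien-1-one, both C3′ epimers, one enol tautomer drawn | CC(C)=CCCC(C)(O)[C@@H](CC=C(C)C)C[C@]1(CC=C(C)C)C(=O)C(C(=O)C(C)C)=C(O)C(Cl)=C1O | intermediate
14 | (6R)-4,4-dichloro-3-hydroxy-6-[(2S)-3-hydroxy-3,7-dimethyl-2-(3-methylbut-2-en-1-yl)oct-6-en-1-yl]-6-(3-methylbut-2-en-1-yl)-2-(2-methylpropanoyl)cyclohex-2-ene-1,5-dione, both C3′ epimers, not isolated (same geometry at the ring stereocentre as 13; the descriptor changes through CIP priorities) | CC(C)=CCCC(C)(O)[C@@H](CC=C(C)C)C[C@]1(CC=C(C)C)C(=O)C(C(=O)C(C)C)=C(O)C(Cl)(Cl)C1=O | intermediate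
15 | (1R,5R,7S,8R)-3,3-dichloro-8-methyl-5,7-bis(3-methylbut-2-en-1-yl)-8-(4-methylpent-3-en-1-yl)-1-(2-methylpropanoyl)bicyclo[3.3.1]nonane-2,4,9-trione, not isolated (same geometry as 16; C1/C5 descriptors change through CIP priorities) | CC(C)=CCC[C@]1(C)[C@@H](CC=C(C)C)C[C@]2(CC=C(C)C)C(=O)[C@@]1(C(=O)C(C)C)C(=O)C(Cl)(Cl)C2=O | intermediate
16 | (1S,5S,7S,8R)-4-hydroxy-8-methyl-5,7-bis(3-methylbut-2-en-1-yl)-8-(4-methylpent-3-en-1-yl)-1-(2-methylpropanoyl)bicyclo[3.3.1]non-3-ene-2,9-dione | CC(C)=CCC[C@]1(C)[C@@H](CC=C(C)C)C[C@]2(CC=C(C)C)C(=O)[C@@]1(C(=O)C(C)C)C(=O)C=C2O | target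

**Totals**
Total step count: 7. Longest linear sequence: 6 steps (steps 1, 2, 4, 5, 6, 7 from phloroglucinol; step 3 is the one-step side branch).

**Three steps most likely to fail, each with a fallback**

Step 7 is the most likely to fail. The triketone enol carbon C1 is a weak nucleophile, so the C8 cation may rest as the cyclic enol ether on O9, lose a proton, or take a 1,2-hydride shift from C7. The methyl/homoprenyl face selectivity at C8 is only sterically biased. The gem-dichloro diketone can also pass on Cl+ or open by retro-Claisen cleavage. The fallback sets out from 13 and changes both the regiocontrol element and the ionisation mode. TMSCHN2 (toluene/MeOH, 0 °C) methylates the non-chelated chloro-enol hydroxyl to give the O-methyl enol ether F1, which silences C3 and O4 without a second chlorine. The tertiary alcohol is then ionised under basic conditions (MsCl, Et3N, CH2Cl2, −20 °C to rt) so that the much more nucleophilic triketonate anion attacks C8, giving the bicyclic chloro methoxy enone F2. LiCl in DMSO at 120 °C cleaves the methyl ether to the bicyclic chloro enol F3, and Zn/AcOH removes the chlorine, which comes back to the route at 16.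

Step 6 is the second risk. Enantioface control in an SN2 C-alkylation of this ion pair is untested, and O-prenylation or attack at the chlorinated carbon may compete. The fallback sets out from 11 and replaces catalyst control by separation with recycling. Prenylation without a chiral catalyst (prenyl bromide, aqueous KOH, 0 °C) gives 13 together with its C5 epimer F4; these are diastereomers because C7 is already fixed and are separated by chromatography. The C5 epimer F4 is returned to 11 by palladium-mediated deprenylation (Pd(PPh3)4, morpholine, THF), which cleaves only the prenyl group on the doubly activated C5. The recycled 11 is prenylated again, and the sequence comes back to the route at 13.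

Step 4 is the third risk. An uncatalysed, racemic conjugate addition of the very nucleophilic arene, or later epimerisation of the α-keto stereocentre, may erode the ee. The fallback sets out from 5 (with 8) and replaces asymmetric catalysis by resolution with recycling. Simple base catalysis (Et3N, THF, rt) gives the racemate, which consists of 9 and the (3R)-enantiomer F5. These are separated on a chiral stationary phase (preparative SFC). The (3R)-enantiomer F5 is racemised through the ketone enol with DBU and resubmitted, and the sequence comes back to the route at 9.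

**Further compounds**
F1 | step 7 | (6S)-4-chloro-3-hydroxy-5-methoxy-6-[(2S)-3-hydroxy-3,7-dimethyl-2-(3-methylbut-2-en-1-yl)oct-6-en-1-yl]-6-(3-methylbut-2-en-1-yl)-2-(2-methylpropanoyl)cyclohexa-2,4-dien-1-one (both C3′ epimers) | CC(C)=CCCC(C)(O)[C@@H](CC=C(C)C)C[C@]1(CC=C(C)C)C(=O)C(C(=O)C(C)C)=C(O)C(Cl)=C1OC
F2 | step 7 | (1R,5S,7S,8R)-3-chloro-4-methoxy-8-methyl-5,7-bis(3-methylbut-2-en-1-yl)-8-(4-methylpent-3-en-1-yl)-1-(2-methylpropanoyl)bicyclo[3.3.1]non-3-ene-2,9-dione | CC(C)=CCC[C@]1(C)[C@@H](CC=C(C)C)C[C@]2(CC=C(C)C)C(=O)[C@@]1(C(=O)C(C)C)C(=O)C(Cl)=C2OC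
F3 | step 7 | (1R,5S,7S,8R)-3-chloro-4-hydroxy-8-methyl-5,7-bis(3-methylbut-2-en-1-yl)-8-(4-methylpent-3-en-1-yl)-1-(2-methylpropanoyl)bicyclo[3.3.1]non-3-ene-2,9-dione | CC(C)=CCC[C@]1(C)[C@@H](CC=C(C)C)C[C@]2(CC=C(C)C)C(=O)[C@@]1(C(=O)C(C)C)C(=O)C(Cl)=C2O
F4 | step 6 | (6R)-4-chloro-3,5-dihydroxy-6-[(2S)-3-hydroxy-3,7-dimethyl-2-(3-methylbut-2-en-1-yl)oct-6-en-1-yl]-6-(3-methylbut-2-en-1-yl)-2-(2-methylpropanoyl)cyclohexa-2,4-dien-1-one (C5 epimer of 13, both C3′ epimers) | CC(C)=CCCC(C)(O)[C@@H](CC=C(C)C)C[C@@]1(CC=C(C)C)C(=O)C(C(=O)C(C)C)=C(O)C(Cl)=C1O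
F5 | step 4 | (3R)-3-{[3-chloro-2,4,6-trihydroxy-5-(2-methylpropanoyl)phenyl]methyl}-6-methylhept-5-en-2-one (enantiomer of 9) | CC(=O)[C@H](CC=C(C)C)Cc1c(O)c(Cl)c(O)c(C(=O)C(C)C)c1O
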